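## Retrosynthetic overview

1. In the cyclohexane ring, the quaternary carbon (CH3, vinyl) and the neighbouring CH (isopropenyl) are joined by a ring bond that is the central σ-bond of a hexa-1,5-diene. Cutting this bond (retro-3,3'-allyl–allyl coupling, a metal-templated retro-Cope) opens the ring to an acyclic (E,E)-bis-allylic dicarbonate with a single stereocentre.
2. The spiro-dihydropyran is disconnected by a retro-hetero-Diels–Alder reaction into an acyclic 2-substituted acrolein (1-oxadiene) and the exocyclic methylene of commercial (+)-alantolactone.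
3. The acyclic enal comes from (S)-limonene, which supplies the one bought stereocentre and 10 of the 15 carbons: oxygenation of the isopropenyl CH3, cleavage of the ring alkene, Wittig and Horner–Wadsworth–Emmons olefinations, reduction, carbonates.
4. Ring order: decalin and γ-lactone (bought with alantolactone), then the dihydropyran (hetero-Diels–Alder), then the cyclohexane (Pd-catalysed borylative allyl–allyl cyclisation), which sets two stereocentres from the bought one and gives the target directly.

Key step: step 12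

Remark: commercial (+)-alantolactone is taken as (3aR,5S,8aR,9aR), which matches the eudesmanolide half of the target. The elemane half has the β-elemene relative configuration in the (1R,2R,4S) series, so (S)-limonene is required. Locants for that half: C-10 quaternary ring carbon (C-14 methyl, C-1/C-2 vinyl), C-5 ring CH with isopropenyl (C-4, C-3, C-15), C-7 ring CH bearing C-11 (C-12 = O–CH=, C-13 = pyran CH2); primed locants refer to alantolactone.

## Route

Step 1
Reactants: 1 (S)-(−)-limonene, (4S)-1-methyl-4-(prop-1-en-2-yl)cyclohex-1-ene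
Product: 4 2-[(1S)-4-methylcyclohex-3-en-1-yl]prop-2-en-1-ol, via allyllithium 2 (not isolated), via allylboronate 3 (not isolated)
Conditions: n-BuLi, TMEDA, hexane, rt; B(OMe)3, THF, −78 °C to rt; 30% H2O2, aq. NaOH, 0 °C
Reagents that add atoms: hydrogen peroxide, OO
Why: Allylic lithiation with n-BuLi·TMEDA should take the isopropenyl CH3 (least hindered, most acidic allylic C–H) to give the symmetrical 2-substituted allyllithium, and borylation followed by oxidation of the C–B bond places the hydroxyl on that carbon without touching the ring stereocentre.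

Step 2
Reactants: 4 2-[(1S)-4-methylcyclohex-3-en-1-yl]prop-2-en-1-ol
Product: 5 tert-butyl{2-[(1S)-4-methylcyclohex-3-en-1-yl]prop-2-enyloxy}diphenylsilane
Conditions: TBDPSCl, imidazole, DMF, rt
Reagents that add atoms: tert-butyl(chloro)diphenylsilane, CC(C)(C)[Si](Cl)(c1ccccc1)c1ccccc1
Why: Standard silylation of a primary allylic alcohol; the TBDPS ether is chosen because it should survive the acidic periodate cleavage and the later hydride and base steps.

Step 3
Reactants: 5 tert-butyl{2-[(1S)-4-methylcyclohex-3-en-1-yl]prop-2-enyloxy}diphenylsilane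
Product: 6 1,2-epoxide of 5 (cis/trans mixture at the epoxide carbons, 4S)
Conditions: mCPBA (1.05 equiv), NaHCO3, CH2Cl2, 0 °C
Reagents that add atoms: 3-chloroperbenzoic acid, OOC(=O)c1cccc(Cl)c1
Why: Prilezhaev epoxidation should select the electron-rich trisubstituted ring alkene over the 1,1-disubstituted alkene deactivated by the allylic silyloxy group; the epoxide diastereomers converge in the next step.

Step 4
Reactants: 6 1,2-epoxide of 5
Product: 7 (3S)-3-[3-(tert-butyldiphenylsilyloxy)prop-1-en-2-yl]-6-oxoheptanal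
Conditions: H5IO6, THF/H2O, 0 °C to rt
Reagents that add atoms: water, O
Why: Periodic acid opens the epoxide to the glycol and cleaves it in the same pot (Malaprade-type cleavage), turning both epoxide carbons into carbonyls; the stereocentre is β to the aldehyde and cannot epimerise.

Step 5
Reactants: 7 (3S)-3-[3-(tert-butyldiphenylsilyloxy)prop-1-en-2-yl]-6-oxoheptanal
Product: 8 ethyl (2E,5S)-5-[3-(tert-butyldiphenylsilyloxy)prop-1-en-2-yl]-2-methyl-8-oxonon-2-enoate
Conditions: Ph3P=C(CH3)CO2Et, CH2Cl2, rt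
Reagents that add atoms: ethyl 2-(triphenyl-λ5-phosphanylidene)propanoate, CCOC(=O)C(C)=P(c1ccccc1)(c1ccccc1)c1ccccc1
Why: A stabilised Wittig ylide reacts with the aldehyde and not with the methyl ketone at room temperature, and gives the (E)-2-methyl enoate under the usual thermodynamic control.

Step 6
Reactants: 8 ethyl (2E,5S)-5-[3-(tert-butyldiphenylsilyloxy)prop-1-en-2-yl]-2-methyl-8-oxonon-2-enoate
Product: 9 diethyl (2E,5S,8E)-5-[3-(tert-butyldiphenylsilyloxy)prop-1-en-2-yl]-2,8-dimethyldeca-2,8-dienedioate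
Conditions: (EtO)2P(O)CH2CO2Et, NaH, THF, 0 °C to 50 °C; minor (8Z) isomer removed by chromatography
Reagents that add atoms: triethyl phosphonoacetate, CCOC(=O)CP(=O)(OCC)OCC
Why: Horner–Wadsworth–Emmons olefination of the methyl ketone should favour the (E)-trisubstituted enoate (larger chain anti to the ester), and the geometric purity needed for the key step is secured by separating the minor isomer here.

Step 7
Reactants: 9 diethyl (2E,5S,8E)-5-[3-(tert-butyldiphenylsilyloxy)prop-1-en-2-yl]-2,8-dimethyldeca-2,8-dienedioate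
Product: 10 (2E,5S,8E)-5-[3-(tert-butyldiphenylsilyloxy)prop-1-en-2-yl]-2,8-dimethyldeca-2,8-diene-1,10-diol
Conditions: DIBAL-H (5 equiv), CH2Cl2, −78 °C to −20 °C; Rochelle salt work-up
Reagents that add atoms: none
Why: DIBAL-H reduces both enoates by 1,2-addition to the allylic alcohols without touching the alkene geometries or the silyl ether.

Step 8
Reactants: 10 (2E,5S,8E)-5-[3-(tert-butyldiphenylsilyloxy)prop-1-en-2-yl]-2,8-dimethyldeca-2,8-diene-1,10-diol
Product: 11 di-tert-butyl (2E,5S,8E)-5-[3-(tert-butyldiphenylsilyloxy)prop-1-en-2-yl]-2,8-dimethyldeca-2,8-diene-1,10-diyl biscarbonate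
Conditions: Boc2O, Bu4NHSO4 (cat.), aq. NaOH, CH2Cl2, 0 °C to rt
Reagents that add atoms: di-tert-butyl dicarbonate, CC(C)(C)OC(=O)OC(=O)OC(C)(C)C
Why: Phase-transfer acylation of primary allylic alcohols with Boc2O is the standard entry to allylic tert-butyl carbonates; tert-butyl rather than methyl carbonates are chosen because the tert-butoxide released later does not attack a π-allylpalladium to form an ether.

Step 9
Reactants: 11 di-tert-butyl (2E,5S,8E)-5-[3-(tert-butyldiphenylsilyloxy)prop-1-en-2-yl]-2,8-dimethyldeca-2,8-diene-1,10-diyl biscarbonate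
Product: 12 di-tert-butyl (2E,5S,8E)-5-(3-hydroxyprop-1-en-2-yl)-2,8-dimethyldeca-2,8-diene-1,10-diyl biscarbonate
Conditions: TBAF, AcOH (1:1), THF, 0 °C to rt
Reagents that add atoms: none
Why: Buffered fluoride cleaves the Si–O bond, and the carbonates should be stable to it.

Step 10
Reactants: 12 di-tert-butyl (2E,5S,8E)-5-(3-hydroxyprop-1-en-2-yl)-2,8-dimethyldeca-2,8-diene-1,10-diyl biscarbonate
Product: 13 di-tert-butyl (2E,5S,8E)-2,8-dimethyl-5-(3-oxoprop-1-en-2-yl)deca-2,8-diene-1,10-diyl biscarbonate
Conditions: activated MnO2, CH2Cl2, rt; used at once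
Reagents that add atoms: none
Why: MnO2 oxidises the only free (allylic) alcohol to the 2-substituted acrolein under neutral conditions.

Step 11
Reactants: 13 di-tert-butyl (2E,5S,8E)-2,8-dimethyl-5-(3-oxoprop-1-en-2-yl)deca-2,8-diene-1,10-diyl biscarbonate; 14 (+)-alantolactone
Product: 15 hetero-Diels–Alder adduct: spiro[11',13'-dihydroalantolactone-11',2-(3,4-dihydro-2H-pyran)] carrying at C-5 of the pyran the (2E,5S,8E)-1,10-bis(tert-butoxycarbonyloxy)-2,8-dimethyldeca-2,8-dien-5-yl chain, pyran oxygen on the H-7'/H-8' face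
Conditions: 14 (3 equiv), BHT (cat.), toluene (2 M), 100 °C, sealed tube
Reagents that add atoms: none
Why: Thermal hetero-Diels–Alder reaction in the acrolein-dimer mode, with the enal as 1-oxadiene and the exocyclic methylene as dienophile, should join the two CH2 termini and bond oxygen to the lactone α-carbon; addition to the convex face of the cis-fused lactone (the H-7'/H-8' face, anti to the decalin) sets the spiro centre, and excess 14 suppresses homodimerisation of 13.

Step 12
Reactants: 15 hetero-Diels–Alder adduct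
Product: 18 CNP0175206.1, via allylboronate 16 (not isolated), via palladacycle 17 (not isolated)
Conditions: Pd2(dba)3 (5 mol%), 1,2-bis(diphenylphosphino)benzene (12 mol%), B2pin2 (1.05 equiv, syringe pump), THF (0.005 M), 60 °C
Reagents that add atoms: none
Why: Proposed new method: Pd(0) ionises one allylic carbonate (loss of CO2 and tert-butoxide), the alkoxide-activated B2pin2 borylates that π-allyl to give allylboronate 16 (the regioisomer borylated at the other terminus converges), and ionisation of the second carbonate followed by intramolecular B-to-Pd transmetalation gives the bis(η1-allyl)palladacycle 17, which forms the C-5–C-10 bond by 3,3'-reductive elimination, in effect a palladium-templated Cope-type closure of the seco-germacrane chain. The closest known reaction types are the Pd-catalysed allylic borylation of allyl carbonates with B2pin2, the Pd/diphosphine-catalysed branch-selective allylboronate–allyl electrophile coupling that builds adjacent quaternary and tertiary carbons, the Pd-catalysed intramolecular allylmetal–allyl carboxylate coupling to trans-1,2-divinylcycloalkanes and the Ni(0) cyclisation of bis-allylic dihalides; what is new is their merger into one reductive cyclisation of a bis-carbonate. The cyclohexane closes between the two γ-carbons of the allyl units, so that both π-bonds end up exocyclic (vinyl and isopropenyl), through a chair-like seven-membered Pd-containing transition state fused to the nascent chair cyclohexane. C-7, the only stereocentre of the chain, takes the equatorial position of that chair and so selects the faces of both allyl termini, while the (E) geometry of each places C-14 on C-10 and H on C-5 axial; C-10 and C-5 are therefore set together as 10R,5R (vinyl trans to isopropenyl, isopropenyl cis to the C-7 substituent). The step needs γ,γ'-coupling over α,α'-coupling (ten-membered ring) and α,γ'-coupling (eight-membered rings), which the small-bite-angle diphosphine and the kinetic preference for a six-membered ring should secure, and cyclisation over double borylation or oligomerisation, which high dilution and slow addition of B2pin2 should secure. The enol ether, the lactone, the trisubstituted alkene and the stereocentres of the alantolactone half should be inert under these neutral conditions.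

## Compound list

1 | (S)-(−)-limonene | CC1=CC[C@H](CC1)C(C)=C | starting material
2 | {2-[(1S)-4-methylcyclohex-3-en-1-yl]prop-2-enyl}lithium | CC1=CC[C@H](CC1)C(=C)C[Li] | intermediate
3 | dimethyl {2-[(1S)-4-methylcyclohex-3-en-1-yl]prop-2-enyl}boronate | CC1=CC[C@H](CC1)C(=C)CB(OC)OC | intermediate
4 | 2-[(1S)-4-methylcyclohex-3-en-1-yl]prop-2-en-1-ol | CC1=CC[C@H](CC1)C(=C)CO | intermediate
5 | tert-butyl{2-[(1S)-4-methylcyclohex-3-en-1-yl]prop-2-enyloxy}diphenylsilane | CC1=CC[C@H](CC1)C(=C)CO[Si](c1ccccc1)(c1ccccc1)C(C)(C)C | intermediate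
6 | 1,2-epoxide of 5 (epoxide carbons unassigned, cis/trans mixture; 4S) | CC12OC1C[C@H](CC2)C(=C)CO[Si](c1ccccc1)(c1ccccc1)C(C)(C)C | intermediate
7 | (3S)-3-[3-(tert-butyldiphenylsilyloxy)prop-1-en-2-yl]-6-oxoheptanal | O=CC[C@H](CCC(C)=O)C(=C)CO[Si](c1ccccc1)(c1ccccc1)C(C)(C)C | intermediate
8 | ethyl (2E,5S)-5-[3-(tert-butyldiphenylsilyloxy)prop-1-en-2-yl]-2-methyl-8-oxonon-2-enoate | CCOC(=O)/C(C)=C/C[C@H](CCC(C)=O)C(=C)CO[Si](c1ccccc1)(c1ccccc1)C(C)(C)C | intermediate
9 | diethyl (2E,5S,8E)-5-[3-(tert-butyldiphenylsilyloxy)prop-1-en-2-yl]-2,8-dimethyldeca-2,8-dienedioate | CCOC(=O)/C=C(\C)CC[C@@H](C/C=C(\C)C(=O)OCC)C(=C)CO[Si](c1ccccc1)(c1ccccc1)C(C)(C)C | intermediate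
10 | (2E,5S,8E)-5-[3-(tert-butyldiphenylsilyloxy)prop-1-en-2-yl]-2,8-dimethyldeca-2,8-diene-1,10-diol | OC/C=C(\C)CC[C@@H](C/C=C(\C)CO)C(=C)CO[Si](c1ccccc1)(c1ccccc1)C(C)(C)C | intermediate
11 | di-tert-butyl (2E,5S,8E)-5-[3-(tert-butyldiphenylsilyloxy)prop-1-en-2-yl]-2,8-dimethyldeca-2,8-diene-1,10-diyl biscarbonate | CC(C)(C)OC(=O)OC/C=C(\C)CC[C@@H](C/C=C(\C)COC(=O)OC(C)(C)C)C(=C)CO[Si](c1ccccc1)(c1ccccc1)C(C)(C)C | intermediate
12 | di-tert-butyl (2E,5S,8E)-5-(3-hydroxyprop-1-en-2-yl)-2,8-dimethyldeca-2,8-diene-1,10-diyl biscarbonate | CC(C)(C)OC(=O)OC/C=C(\C)CC[C@@H](C/C=C(\C)COC(=O)OC(C)(C)C)C(=C)CO | intermediate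
13 | di-tert-butyl (2E,5S,8E)-2,8-dimethyl-5-(3-oxoprop-1-en-2-yl)deca-2,8-diene-1,10-diyl biscarbonate | CC(C)(C)OC(=O)OC/C=C(\C)CC[C@@H](C/C=C(\C)COC(=O)OC(C)(C)C)C(=C)C=O | intermediate
14 | (+)-alantolactone, (3aR,5S,8aR,9aR) | C[C@H]1CCC[C@]2(C)C[C@H]3OC(=O)C(=C)[C@H]3C=C12 | starting material
15 | hetero-Diels–Alder adduct of 13 and 14 (spiro-dihydropyran lactone with the acyclic bis-carbonate chain) | CC(C)(C)OC(=O)OC/C=C(\C)CC[C@H](C2=CO[C@@]3(CC2)C(=O)O[C@@H]2C[C@@]4(C)CCC[C@H](C)C4=C[C@@H]23)C/C=C(\C)COC(=O)OC(C)(C)C | intermediate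
16 | mono-allylboronate of 15 (Bpin at C-3, carbonate at C-2) | CC(C)(C)OC(=O)OC/C=C(\C)CC[C@H](C2=CO[C@@]3(CC2)C(=O)O[C@@H]2C[C@@]4(C)CCC[C@H](C)C4=C[C@@H]23)C/C=C(\C)CB1OC(C)(C)C(C)(C)O1 | intermediate
17 | bis(η1-allyl)palladium(II) chelate, Pd bonded to C-2 and C-3, 1,2-bis(diphenylphosphino)benzene as ligand | C1/C=C(\C)CC[C@H](C2=CO[C@@]3(CC2)C(=O)O[C@@H]2C[C@@]4(C)CCC[C@H](C)C4=C[C@@H]23)C/C=C(\C)C[Pd]12[P](c3ccccc3)(c3ccccc3)c3ccccc3[P]2(c2ccccc2)c2ccccc2 | intermediate
18 | CNP0175206.1: spiro[11',13'-dihydroalantolactone-11',2-(3,4-dihydro-2H-pyran)] with a (1S,3R,4R)-4-ethenyl-4-methyl-3-(prop-1-en-2-yl)cyclohexyl group at C-5 of the pyran | C=C[C@@]1(C)CC[C@H](C2=CO[C@@]3(CC2)C(=O)O[C@@H]2C[C@@]4(C)CCC[C@H](C)C4=C[C@@H]23)C[C@@H]1C(=C)C | target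

## Step count and risks

Total step count: 12. Longest linear sequence: 12 steps (1 to 18); alantolactone 14 enters at step 11.

**Step 12 (key step).** The mono-boronate may be borylated a second time or couple intermolecularly, the π-allylpalladium may lose a β-hydrogen to give dienes, and the chair preference may be incomplete. The fallback uses known chemistry, the Ni(0)-promoted reductive cyclisation of a bis-allylic dihalide to a vinyl/isopropenyl cyclohexane, and keeps the ring order. It sets out from diol 10. Mesylation and chloride exchange without allylic transposition (MsCl, LiCl, 2,4,6-collidine, DMF, 0 °C) should give (2E,5S,8E)-1,10-dichloro-2,8-dimethyl-5-[3-(tert-butyldiphenylsilyloxy)prop-1-en-2-yl]deca-2,8-diene F1. HF·pyridine should give 2-[(2E,5S,8E)-1,10-dichloro-2,8-dimethyldeca-2,8-dien-5-yl]prop-2-en-1-ol F2, and MnO2 the corresponding prop-2-enal F3. Heating F3 with 14 (toluene, 100 °C, solid NaHCO3) should give the dichloro cycloadduct F4. Ni(cod)2 in DMF/THF at high dilution should then close the cyclohexane through the bis-allylnickel species, and the route comes back at 18, with separation of diastereomers if needed.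

**Step 11.** The flexible 2-substituted acrolein may homodimerise or polymerise faster than it adds to the lactone, the tert-butyl carbonates may be lost thermally, and facial selectivity may be insufficient. The fallback inverts the order of the last two ring closures, so that the cycloaddition is run last on a more hindered, more robust cyclic enal that carries no carbonates. It sets out from diol 10. MsCl/Et3N, then LiBr in THF, should give (2E,5S,8E)-1,10-dibromo-2,8-dimethyl-5-[3-(tert-butyldiphenylsilyloxy)prop-1-en-2-yl]deca-2,8-diene F5. Ni(cod)2 in DMF at high dilution should close the ring to tert-butyl{2-[(1S,3R,4R)-4-ethenyl-4-methyl-3-(prop-1-en-2-yl)cyclohexyl]prop-2-enyloxy}diphenylsilane F6. TBAF should give 2-[(1S,3R,4R)-4-ethenyl-4-methyl-3-(prop-1-en-2-yl)cyclohexyl]prop-2-en-1-ol F7, and MnO2 the corresponding prop-2-enal F8. Heating F8 with excess 14 (neat, 100–120 °C, or under high pressure) comes back to the route at 18.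

**Step 1.** Metalation may be incomplete or may also occur at ring allylic positions, and proton transfer within the allyl anion may erode the adjacent stereocentre. The fallback replaces the early lithiation by a late ene-type chlorination of the isopropenyl group, at a stage where the other two alkenes are deactivated as enoates, and needs no protecting group. It sets out from 1. mCPBA should give (4S)-limonene 1,2-oxide F9, and H5IO6 should give (3S)-6-oxo-3-(prop-1-en-2-yl)heptanal F10. The Wittig reaction of step 5 should give ethyl (2E,5S)-2-methyl-8-oxo-5-(prop-1-en-2-yl)non-2-enoate F11, and the olefination of step 6 should give diethyl (2E,5S,8E)-2,8-dimethyl-5-(prop-1-en-2-yl)deca-2,8-dienedioate F12. Ca(OCl)2/CO2 in CH2Cl2/H2O (HOCl ene-type chlorination) should give diethyl (2E,5S,8E)-5-(3-chloroprop-1-en-2-yl)-2,8-dimethyldeca-2,8-dienedioate F13. DIBAL-H at −78 °C should give (2E,5S,8E)-5-(3-chloroprop-1-en-2-yl)-2,8-dimethyldeca-2,8-diene-1,10-diol F14, and Boc2O with catalytic DMAP its bis(tert-butyl carbonate) F15. Kornblum-type oxidation of the allylic chloride with Me3NO in DMSO comes back to the route at 13.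

## Further compounds

F1 | step 12 | (2E,5S,8E)-1,10-dichloro-2,8-dimethyl-5-[3-(tert-butyldiphenylsilyloxy)prop-1-en-2-yl]deca-2,8-diene | ClC/C=C(\C)CC[C@@H](C/C=C(\C)CCl)C(=C)CO[Si](c1ccccc1)(c1ccccc1)C(C)(C)C
F2 | step 12 | 2-[(2E,5S,8E)-1,10-dichloro-2,8-dimethyldeca-2,8-dien-5-yl]prop-2-en-1-ol | ClC/C=C(\C)CC[C@@H](C/C=C(\C)CCl)C(=C)CO
F3 | step 12 | 2-[(2E,5S,8E)-1,10-dichloro-2,8-dimethyldeca-2,8-dien-5-yl]prop-2-enal | ClC/C=C(\C)CC[C@@H](C/C=C(\C)CCl)C(=C)C=O
F4 | step 12 | hetero-Diels–Alder adduct of F3 and 14 (dichloro analogue of 15) | ClC/C=C(\C)CC[C@H](C2=CO[C@@]3(CC2)C(=O)O[C@@H]2C[C@@]4(C)CCC[C@H](C)C4=C[C@@H]23)C/C=C(\C)CCl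
F5 | step 11 | (2E,5S,8E)-1,10-dibromo-2,8-dimethyl-5-[3-(tert-butyldiphenylsilyloxy)prop-1-en-2-yl]deca-2,8-diene | BrC/C=C(\C)CC[C@@H](C/C=C(\C)CBr)C(=C)CO[Si](c1ccccc1)(c1ccccc1)C(C)(C)C
F6 | step 11 | tert-butyl{2-[(1S,3R,4R)-4-ethenyl-4-methyl-3-(prop-1-en-2-yl)cyclohexyl]prop-2-enyloxy}diphenylsilane | C=C[C@@]1(C)CC[C@H](C(=C)CO[Si](c2ccccc2)(c2ccccc2)C(C)(C)C)C[C@@H]1C(=C)C
F7 | step 11 | 2-[(1S,3R,4R)-4-ethenyl-4-methyl-3-(prop-1-en-2-yl)cyclohexyl]prop-2-en-1-ol | C=C[C@@]1(C)CC[C@H](C(=C)CO)C[C@@H]1C(=C)C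
F8 | step 11 | 2-[(1S,3R,4R)-4-ethenyl-4-methyl-3-(prop-1-en-2-yl)cyclohexyl]prop-2-enal | C=C[C@@]1(C)CC[C@H](C(=C)C=O)C[C@@H]1C(=C)C
F9 | step 1 | (4S)-limonene 1,2-oxide (cis/trans mixture) | CC12OC1C[C@H](CC2)C(C)=C
F10 | step 1 | (3S)-6-oxo-3-(prop-1-en-2-yl)heptanal | O=CC[C@H](CCC(C)=O)C(C)=C
F11 | step 1 | ethyl (2E,5S)-2-methyl-8-oxo-5-(prop-1-en-2-yl)non-2-enoate | CCOC(=O)/C(C)=C/C[C@H](CCC(C)=O)C(C)=C
F12 | step 1 | diethyl (2E,5S,8E)-2,8-dimethyl-5-(prop-1-en-2-yl)deca-2,8-dienedioate | CCOC(=O)/C=C(\C)CC[C@@H](C/C=C(\C)C(=O)OCC)C(C)=C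
F13 | step 1 | diethyl (2E,5S,8E)-5-(3-chloroprop-1-en-2-yl)-2,8-dimethyldeca-2,8-dienedioate | CCOC(=O)/C=C(\C)CC[C@@H](C/C=C(\C)C(=O)OCC)C(=C)CCl
F14 | step 1 | (2E,5S,8E)-5-(3-chloroprop-1-en-2-yl)-2,8-dimethyldeca-2,8-diene-1,10-diol | OC/C=C(\C)CC[C@@H](C/C=C(\C)CO)C(=C)CCl
F15 | step 1 | di-tert-butyl (2E,5S,8E)-5-(3-chloroprop-1-en-2-yl)-2,8-dimethyldeca-2,8-diene-1,10-diyl biscarbonate | CC(C)(C)OC(=O)OC/C=C(\C)CC[C@@H](C/C=C(\C)COC(=O)OC(C)(C)C)C(=C)CCl
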